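**Retrosynthetic overview**

1. Target 16 ⇐ bis-TIPS ether 15 by desilylation of the two phenols.
2. The carbocycle of 15 is a 4-vinylcyclohexene. Its bond C(Me)(alkenyl)–CH(coumarinyl) joins the tertiary end of one 1-(coumarin-3-yl)-3-methylallyl unit to the coumarinyl-bearing end of a second, identical unit. A formal [1,3] shift therefore leads back from the six-membered ring to the four-membered ring of meso cis-1,2-dimethyl-1,2-bis[(E)-2-(coumarin-3-yl)ethenyl]cyclobutane 13 (ring expansion by two atoms, Ni(0)/chiral carbene).
3. Enabling feature: the C1–C2 bond of cyclobutane 13 is strained, fully substituted and doubly allylic, and its two alkenyl arms are enantiotopic. One catalyst-controlled event can thus set the cyclohexene, the quaternary carbon and both stereocentres.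
4. 13 ⇐ twofold Horner–Wadsworth–Emmons reaction of meso dialdehyde 12 (from 2,3-dimethylmaleic anhydride and ethylene by [2+2], LiAlH4, Swern) with phosphonate 7.
5. 7 ⇐ 2-methoxyresorcinol (Vilsmeier, Perkin, TIPS, NBS, Arbuzov). Ring order: coumarin rings, then the cyclobutane, then the cyclohexene last.

Key step: step 10

Remark on the chemistry: which antipode of the chiral carbene in step 10 leads to the (1R,6R) series cannot be predicted; it is fixed by a ligand screen, and the mirror-image ligand would give the enantiomer.

**Route**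

Step 1
Reactants: 1 2-methoxybenzene-1,3-diol (2-methoxyresorcinol)
Product: 2 2,4-dihydroxy-3-methoxybenzaldehyde
Conditions: POCl3, DMF, MeCN, 0 → 25 °C; then H2O, 50 °C
Reagents that add atoms: N,N-dimethylformamide CN(C)C=O (formyl carbon); water O (formyl oxygen)
Why: Vilsmeier–Haack formylation should occur at C4 (equivalent to C6), the only position ortho to one hydroxyl and para to the other, so a single aldehyde is expected, as is known for resorcinols.

Step 2
Reactants: 2 2,4-dihydroxy-3-methoxybenzaldehyde
Product: 4 7-hydroxy-8-methoxy-3-methyl-2H-chromen-2-one, via propanoate ester 3 (not isolated)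
Conditions: (EtCO)2O, EtCO2Na, 160 °C; then MeOH, cat. HCl, 60 °C
Reagents that add atoms: propanoic anhydride CCC(=O)OC(=O)CC
Why: Perkin coumarin synthesis (O-propanoylation, intramolecular aldol-type condensation of the aryl propanoate onto the aldehyde, dehydration) should close the pyranone ring with the 3-methyl group in place, and acid-catalysed methanolysis then removes only the aryl propanoate at O7 because the cis-fixed lactone is stable under these conditions.

Step 3
Reactants: 4 7-hydroxy-8-methoxy-3-methyl-2H-chromen-2-one
Product: 5 8-methoxy-3-methyl-7-(triisopropylsilyloxy)-2H-chromen-2-one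
Conditions: TIPSCl, imidazole, DMF, 25 °C
Reagents that add atoms: chlorotri(propan-2-yl)silane CC(C)[Si](Cl)(C(C)C)C(C)C
Why: Standard phenol silylation; the bulky TIPS ether is chosen because it should survive radical bromination, Arbuzov heating, amide base and Ni(0) and can be removed at the end with fluoride.

Step 4
Reactants: 5 8-methoxy-3-methyl-7-(triisopropylsilyloxy)-2H-chromen-2-one
Product: 6 3-(bromomethyl)-8-methoxy-7-(triisopropylsilyloxy)-2H-chromen-2-one
Conditions: NBS, AIBN (cat.), PhCF3, 80 °C
Reagents that add atoms: N-bromosuccinimide O=C1CCC(=O)N1Br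
Why: Wohl–Ziegler bromination, in which hydrogen abstraction from the 3-methyl group gives a radical allylic to C3=C4 and conjugated with the arene; the non-polar radical conditions used for side-chain bromination of methyl alkoxycoumarins should disfavour ionic bromination of the ring.

Step 5
Reactants: 6 3-(bromomethyl)-8-methoxy-7-(triisopropylsilyloxy)-2H-chromen-2-one
Product: 7 diethyl {[8-methoxy-2-oxo-7-(triisopropylsilyloxy)-2H-chromen-3-yl]methyl}phosphonate
Conditions: P(OEt)3 (neat), 120 °C
Reagents that add atoms: triethyl phosphite CCOP(OCC)OCC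
Why: Michaelis–Arbuzov reaction of the reactive allylic bromide should give the phosphonate, as known for 3-(halomethyl)coumarins.

Step 6
Reactants: 8 2,3-dimethylmaleic anhydride; 9 ethylene
Product: 10 (1R,5S)-1,5-dimethyl-3-oxabicyclo[3.2.0]heptane-2,4-dione (cis-1,2-dimethylcyclobutane-1,2-dicarboxylic anhydride, meso)
Conditions: hν (medium-pressure Hg, Pyrex), acetophenone (sensitiser), ethylene-saturated EtOAc, −60 °C
Reagents that add atoms: none
Why: Triplet-sensitised [2+2] photocycloaddition of a maleic anhydride with ethylene; the ring fusion forces the two methyl groups cis, so the meso anhydride is the only possible stereoisomer.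

Step 7
Reactants: 10 (1R,5S)-1,5-dimethyl-3-oxabicyclo[3.2.0]heptane-2,4-dione
Product: 11 [(1R,2S)-1,2-dimethylcyclobutane-1,2-diyl]dimethanol (cis, meso)
Conditions: LiAlH4, THF, 66 °C; Fieser work-up
Reagents that add atoms: none
Why: Exhaustive hydride reduction of the cyclic anhydride should give the 1,4-diol; the quaternary carbons carry no acidic hydrogen and keep their cis relation.

Step 8
Reactants: 11 [(1R,2S)-1,2-dimethylcyclobutane-1,2-diyl]dimethanol
Product: 12 (1R,2S)-1,2-dimethylcyclobutane-1,2-dicarbaldehyde (cis, meso)
Conditions: (COCl)2, DMSO, CH2Cl2, −78 °C; Et3N, −78 → 0 °C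
Reagents that add atoms: none
Why: Swern oxidation, in which both hydroxyls are converted into alkoxysulfonium salts before the base is added, so the two aldehydes form together and lactol or lactone formation is avoided; the α-quaternary aldehydes cannot enolise or epimerise.

Step 9
Reactants: 12 (1R,2S)-1,2-dimethylcyclobutane-1,2-dicarbaldehyde; 7 diethyl {[8-methoxy-2-oxo-7-(triisopropylsilyloxy)-2H-chromen-3-yl]methyl}phosphonate (2.1 equiv)
Product: 13 3,3'-{[(1R,2S)-1,2-dimethylcyclobutane-1,2-diyl]bis[(E)-ethene-2,1-diyl]}bis[8-methoxy-7-(triisopropylsilyloxy)-2H-chromen-2-one] (cis, meso)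
Conditions: 7, NaHMDS, THF, −78 °C; then 12, −78 → 20 °C; product stored cold
Reagents that add atoms: none
Why: Twofold Horner–Wadsworth–Emmons olefination, in which the semi-stabilised phosphonate anion should add to the non-enolisable neopentyl-type aldehydes and eliminate to the E-alkenes; the cis relation on the ring is untouched, so the product stays meso.

Step 10
Reactants: 13 meso cis-1,2-dimethyl-1,2-bis[(E)-2-(coumarin-3-yl)ethenyl]cyclobutane (full name under step 9)
Product: 15 3-[(1R,6R)-3,6-dimethyl-6-{(E)-2-[8-methoxy-2-oxo-7-(triisopropylsilyloxy)-2H-chromen-3-yl]ethenyl}cyclohex-2-en-1-yl]-8-methoxy-7-(triisopropylsilyloxy)-2H-chromen-2-one, via bis-allyl nickelacycle 14 (not isolated)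
Conditions: Ni(cod)2 (10 mol %), bulky C2-symmetric chiral NHC (free carbene, 2,6-bis(1-arylethyl)aryl type, 11 mol %), toluene, 0 → 25 °C, glovebox
Reagents that add atoms: none
Why: Proposed new method: Ni(0) is expected to add oxidatively into the strained, doubly allylic and fully substituted C1–C2 bond of meso 13, so that both ring stereocentres become planar, fluxional allyl termini in the catalyst-bound bis(allyl)nickel(II) species 14; reductive elimination between the tertiary terminus of one allyl and the coumarinyl-bearing terminus of the other then gives 15, overall a formal [1,3] shift that enlarges the four-membered ring by two atoms. The closest known reactions are the Ni(0)-catalysed isomerisation of cis-1,2-divinylcyclobutane to 4-vinylcyclohexene and cycloocta-1,5-diene (the same manifold as Ni-catalysed diene cyclodimerisation) and the Ni(0)/NHC-catalysed vinylcyclopropane-to-cyclopentene rearrangement; new are the tetrasubstituted bond, the quaternary centre that is formed and the enantioselective, desymmetrising variant. The only ring closed is the cyclohexene, by C–C reductive elimination (1,3'-coupling of the two allyl units) through a chair-like six-membered array. The quaternary centre and the adjacent CH(coumarinyl) centre are created together: their relative configuration should follow from the template, because the arm that ends as the (E)-alkenyl group stays on nickel and must sit on the metal face (axial) while the syn aryl group of the other allyl lies pseudo-equatorial, which places aryl cis to alkenyl, and their absolute configuration is controlled by the chiral carbene, which distinguishes the two enantiotopic arms of the meso substrate. The step needs six-ring closure (tertiary to benzylic terminus) in preference to eight-ring closure (benzylic to benzylic) and to return to the cyclobutane; a bulky, strongly σ-donating carbene, the ligand type that steers nickel-bound octadienediyl chains toward vinylcyclohexenes, together with the stability of the unstrained cyclohexene should secure this, and working at or below 25 °C keeps the uncatalysed Cope rearrangement of the cis-dialkenylcyclobutane slow.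

Step 11
Reactants: 15 bis-TIPS ether (full name under step 10)
Product: 16 7-hydroxy-3-[(1R,6R)-6-[(E)-2-(7-hydroxy-8-methoxy-2-oxo-2H-chromen-3-yl)ethenyl]-3,6-dimethylcyclohex-2-en-1-yl]-8-methoxy-2H-chromen-2-one (CNP0264408.1)
Conditions: TBAF, AcOH, THF, 0 °C
Reagents that add atoms: none
Why: Fluoride-induced cleavage of the two aryl silyl ethers, buffered with acetic acid so that neither the lactones nor the 1,5-diene are exposed to strong base; no stereocentre is involved.

**Compound list**

1 | 2-methoxybenzene-1,3-diol (2-methoxyresorcinol) | COc1c(O)cccc1O | starting material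
2 | 2,4-dihydroxy-3-methoxybenzaldehyde | COc1c(O)ccc(C=O)c1O | intermediate
3 | 8-methoxy-3-methyl-2-oxo-2H-chromen-7-yl propanoate | CCC(=O)Oc1ccc2cc(C)c(=O)oc2c1OC | intermediate
4 | 7-hydroxy-8-methoxy-3-methyl-2H-chromen-2-one | COc1c(O)ccc2cc(C)c(=O)oc12 | intermediate
5 | 8-methoxy-3-methyl-7-(triisopropylsilyloxy)-2H-chromen-2-one | COc1c(O[Si](C(C)C)(C(C)C)C(C)C)ccc2cc(C)c(=O)oc12 | intermediate
6 | 3-(bromomethyl)-8-methoxy-7-(triisopropylsilyloxy)-2H-chromen-2-one | COc1c(O[Si](C(C)C)(C(C)C)C(C)C)ccc2cc(CBr)c(=O)oc12 | intermediate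
7 | diethyl {[8-methoxy-2-oxo-7-(triisopropylsilyloxy)-2H-chromen-3-yl]methyl}phosphonate | COc1c(O[Si](C(C)C)(C(C)C)C(C)C)ccc2cc(CP(=O)(OCC)OCC)c(=O)oc12 | intermediate
8 | 2,3-dimethylmaleic anhydride (3,4-dimethylfuran-2,5-dione) | CC1=C(C)C(=O)OC1=O | starting material
9 | ethylene | C=C | starting material
10 | (1R,5S)-1,5-dimethyl-3-oxabicyclo[3.2.0]heptane-2,4-dione (meso) | C[C@]12CC[C@@]1(C)C(=O)OC2=O | intermediate
11 | [(1R,2S)-1,2-dimethylcyclobutane-1,2-diyl]dimethanol (cis, meso) | C[C@]1(CO)CC[C@@]1(C)CO | intermediate
12 | (1R,2S)-1,2-dimethylcyclobutane-1,2-dicarbaldehyde (cis, meso) | C[C@]1(C=O)CC[C@@]1(C)C=O | intermediate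
13 | 3,3'-{[(1R,2S)-1,2-dimethylcyclobutane-1,2-diyl]bis[(E)-ethene-2,1-diyl]}bis[8-methoxy-7-(triisopropylsilyloxy)-2H-chromen-2-one] (cis, meso) | C[C@]1(/C=C/c2cc3ccc(O[Si](C(C)C)(C(C)C)C(C)C)c(OC)c3oc2=O)CC[C@@]1(C)/C=C/c1cc2ccc(O[Si](C(C)C)(C(C)C)C(C)C)c(OC)c2oc1=O | intermediate
14 | catalyst-bound bis(allyl)nickel(II) species, drawn in its σ,σ limiting form as the nine-membered nickelacycle; the carbene ligand on Ni is not drawn; fluxional, no fixed configuration | CC1=CC(c2cc3ccc(O[Si](C(C)C)(C(C)C)C(C)C)c(OC)c3oc2=O)[Ni]C(c2cc3ccc(O[Si](C(C)C)(C(C)C)C(C)C)c(OC)c3oc2=O)C=C(C)CC1 | intermediate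
15 | 3-[(1R,6R)-3,6-dimethyl-6-{(E)-2-[8-methoxy-2-oxo-7-(triisopropylsilyloxy)-2H-chromen-3-yl]ethenyl}cyclohex-2-en-1-yl]-8-methoxy-7-(triisopropylsilyloxy)-2H-chromen-2-one | COc1c(O[Si](C(C)C)(C(C)C)C(C)C)ccc2cc(/C=C/[C@@]3(C)CCC(C)=C[C@H]3c3cc4ccc(O[Si](C(C)C)(C(C)C)C(C)C)c(OC)c4oc3=O)c(=O)oc12 | intermediate
16 | 7-hydroxy-3-[(1R,6R)-6-[(E)-2-(7-hydroxy-8-methoxy-2-oxo-2H-chromen-3-yl)ethenyl]-3,6-dimethylcyclohex-2-en-1-yl]-8-methoxy-2H-chromen-2-one | COc1c(O)ccc2cc(/C=C/[C@@]3(C)CCC(C)=C[C@H]3c3cc4ccc(O)c(OC)c4oc3=O)c(=O)oc12 | target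

**Step count**

Total steps: 11. Longest linear sequence: 8 steps (steps 1–5, 9, 10, 11).

**Three steps most likely to fail**

Step 10 (proposed new method). What may go wrong: closure to the eight-membered ring or return to the four-membered ring in place of six-ring closure; weak facial discrimination by the ligand, so that enantio- or diastereoselectivity is low; competing uncatalysed Cope rearrangement; slow turnover because nickel is held by the lactone alkenes. Fallback with known chemistry, setting out from 7 and returning at 15: phosphonate 7 is condensed with methacrolein (NaHMDS, THF, −78 → 0 °C, Horner–Wadsworth–Emmons) to the monomeric diene 8-methoxy-3-[(E)-3-methylbuta-1,3-dienyl]-7-(triisopropylsilyloxy)-2H-chromen-2-one F1. Triplet-sensitised [2+2] photodimerisation (iridium or thioxanthone sensitiser, visible/near-UV light, concentrated solution, −20 °C) should join two molecules at their CH2 termini through the bis-allylic 1,4-diradical and close mainly to the racemic trans-1,2-dimethyl-1,2-bis[(E)-2-(coumarin-3-yl)ethenyl]cyclobutane F2; the minor meso isomer 13 is removed by chromatography. Heating F2 in toluene at 80–100 °C should effect the uncatalysed diradical [1,3] shift known for trans-1,2-divinylcyclobutanes and give racemic material, that is 15 together with its mirror image, the (1S,6S)-bis-TIPS ether F3; any diastereomer is removed by chromatography. The enantiomers are parted by preparative HPLC on a chiral stationary phase, and 15 goes on to step 11.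

Step 9. What may go wrong: conjugate self-addition of the phosphonate anion to C4 of a second coumarin, base-induced opening of the lactone, or stalling after the first olefination at the hindered aldehyde. Fallback, setting out from 12 and 2 and returning at 13: dialdehyde 12 is methylenated (Ph3P=CH2, THF, 0 °C) to cis-1,2-dimethyl-1,2-divinylcyclobutane F4, kept in solution below 30 °C. Aldehyde 2 and ethyl bromo(triphenylphosphoranylidene)acetate (PhNEt2, reflux) should give 3-bromo-7-hydroxy-8-methoxy-2H-chromen-2-one F5, which is silylated (TIPSCl, imidazole, DMF) to 3-bromo-8-methoxy-7-(triisopropylsilyloxy)-2H-chromen-2-one F6. A twofold Heck reaction of F4 with F6 under room-temperature conditions (Pd2(dba)3, P(t-Bu)3, Cy2NMe, dioxane, 25–35 °C) should give 13; the quaternary ring carbons leave β-hydride elimination only one direction, toward the E-alkenylcoumarin, and the low temperature avoids the Cope rearrangement.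

Step 6. What may go wrong: photodimerisation of the anhydride outrunning capture by ethylene, whose concentration in solution is low. Fallback, setting out from 8 and returning at 10: 8 is irradiated (benzophenone sensitiser) in a large excess of 1,2-dichloroethene, a liquid alkene partner, to 6,7-dichloro-1,5-dimethyl-3-oxabicyclo[3.2.0]heptane-2,4-dione F7 (mixture of chloride epimers). Reductive dechlorination (Zn, AcOH/Et2O) should give 1,5-dimethyl-3-oxabicyclo[3.2.0]hept-6-ene-2,4-dione F8, and hydrogenation (H2, Pd/C, EtOAc) then gives 10.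

**Further compounds**

F1 | step 10 | 8-methoxy-3-[(E)-3-methylbuta-1,3-dienyl]-7-(triisopropylsilyloxy)-2H-chromen-2-one | COc1c(O[Si](C(C)C)(C(C)C)C(C)C)ccc2cc(/C=C/C(C)=C)c(=O)oc12
F2 | step 10 | trans-1,2-dimethyl-1,2-bis{(E)-2-[8-methoxy-2-oxo-7-(triisopropylsilyloxy)-2H-chromen-3-yl]ethenyl}cyclobutane (racemic, one enantiomer drawn) | C[C@]1(/C=C/c2cc3ccc(O[Si](C(C)C)(C(C)C)C(C)C)c(OC)c3oc2=O)CC[C@]1(C)/C=C/c1cc2ccc(O[Si](C(C)C)(C(C)C)C(C)C)c(OC)c2oc1=O
F3 | step 10 | (1S,6S)-enantiomer of 15 | COc1c(O[Si](C(C)C)(C(C)C)C(C)C)ccc2cc(/C=C/[C@]3(C)CCC(C)=C[C@@H]3c3cc4ccc(O[Si](C(C)C)(C(C)C)C(C)C)c(OC)c4oc3=O)c(=O)oc12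
F4 | step 9 | (1R,2S)-1,2-diethenyl-1,2-dimethylcyclobutane (cis, meso) | C[C@]1(C=C)CC[C@@]1(C)C=C
F5 | step 9 | 3-bromo-7-hydroxy-8-methoxy-2H-chromen-2-one | COc1c(O)ccc2cc(Br)c(=O)oc12
F6 | step 9 | 3-bromo-8-methoxy-7-(triisopropylsilyloxy)-2H-chromen-2-one | COc1c(O[Si](C(C)C)(C(C)C)C(C)C)ccc2cc(Br)c(=O)oc12
F7 | step 6 | 6,7-dichloro-1,5-dimethyl-3-oxabicyclo[3.2.0]heptane-2,4-dione (cis ring fusion, chloride epimers) | C[C@]12C(Cl)C(Cl)[C@@]1(C)C(=O)OC2=O
F8 | step 6 | (1R,5S)-1,5-dimethyl-3-oxabicyclo[3.2.0]hept-6-ene-2,4-dione | C[C@]12C=C[C@@]1(C)C(=O)OC2=O
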